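Compound numbers refer to the steps and to the compound list after them.

## Analysis of the target

The target is a flavanone, (2R,3R)-2-(2,5-dihydroxy-4-methoxyphenyl)-3,5,6,7-tetramethoxychroman-4-one. Ring A is a benzo ring with methoxy groups at C5, C6 and C7 and one hydrogen at C8, ring C is a dihydropyran-4-one (O1, C2, C3, C4) fused to ring A through C4a and C8a, and ring B is a methoxyhydroquinone bound through C1′ to C2. C2 (R) and C3 (R) are the only stereocenters; they are adjacent and trans, so the C2 aryl group and the C3 methoxy group can both be equatorial, which is also the more stable relative arrangement. The molecule is fragile in three ways: ring B is a hydroquinone (2′-OH and 5′-OH are para) and oxidises easily, C3–H is alpha to the C4 ketone, and the O1–C2 bond is beta to that ketone and benzylic to an electron-rich ring, so base can open ring C to an achiral alpha-methoxychalcone and erase both centres at once. For the same reason the C3 methyl ether cannot be placed on a finished 3-hydroxyflavanone with base; it has to arrive inside a building block. The difficulty is therefore to set C3 absolutely while it cannot enolise, to let C2 follow from C3, and to introduce the ketone and the free hydroquinone only at the end. The feature that allows this is the way ring C hangs on ring A: O1 sits on C8a and C4 on the neighbouring C4a, which is the atom pattern of an ortho-quinone methide of ring A, and C2 and C3 with its methoxy group are the two carbons of methoxyacetaldehyde once the C2–C1′ bond is set aside. The bonds O1–C2 and C3–C4 can then be formed together with C4 still a methylene group, and that methylene is activated for later oxidation by O1 and the C5 methoxy group (ortho to C4a) and the C7 methoxy group (para).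

## Retrosynthetic reasoning

**12 to 11 (two O–benzyl bonds of ring B).** The free hydroquinone is the most oxidation-prone part of 12, so it is unmasked last. Both ring B hydroxyls are carried as benzyl ethers in 11, which a single neutral hydrogenolysis removes without touching the base-sensitive flavanone.

**11 to 10 to 9 (oxidation level of C4).** The ketone is traced back through the benzylic alcohol 10 to the methylene compound 9. Removing the carbonyl here, instead of carrying it through the route, means that C3 is not alpha to a carbonyl and O1–C2 is not beta to one until the penultimate step, so neither stereocenter can be lost by enolisation or ring opening earlier. The forward reaction has to abstract hydride from C4, where the cation is stabilised by O1, the C5 methoxy and the C7 methoxy group, and not from C2.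

**9 to 8 (O–benzyl at C2′).** The second benzyl ether is disconnected to the free phenol 8. The phenol is needed in 8 because it is what directs ring B onto C2 in the preceding step; it is capped afterwards because a para-alkoxyphenol would not survive the quinone oxidant of the C4 oxidation.

**8 to 6 and 7 (C2–C1′ bond).** Cutting between C2 and C1′ turns C2 into an oxocarbenium ion, that is the lactol 6, and ring B into the phenol 7 as nucleophile. This is preferred to any cut inside ring B because 7 already has the full oxygen pattern: its carbon ortho to the hydroxyl and para to the methoxy group is the most nucleophilic, and the position para to the hydroxyl is blocked by the benzyloxy group. The gain is convergence and relay of stereochemistry: the forward Friedel–Crafts reaction only has to add ring B trans to the C3 methoxy group, which is both the kinetic and the thermodynamic outcome.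

**6 to 3 and 4 through 5 (O1–C2 and C3–C4 bonds, ring C).** Both bonds of ring C that do not belong to ring A's own substituents are cut at once. Ring A with O1 and C4 becomes the ortho-quinone methide 5, released from the hydroxybenzyl alcohol 3, and C2–C3 becomes methoxyacetaldehyde 4, activated as a chiral enamine. The cut is made here because the polarity fits without adjustment: the enamine carbon that bears the methoxy group is nucleophilic and the methide carbon electrophilic, while the phenoxide oxygen is nucleophilic and the iminium carbon electrophilic. The forward reaction has to form C3–C4 with facial control by the amine catalyst and then close ring C; it creates C3 absolutely, and C2 at the aldehyde oxidation level, exactly what the next step needs.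

**3 to 2 to 1 (the benzylic carbon of ring A).** The hydroxymethyl group is taken back to a formyl group in 2 and then removed to give the symmetric phenol 1. The two positions ortho to the hydroxyl of 1 are equivalent and the para position is occupied, so ortho-formylation has only one possible product and the key-step precursor is reached in two steps.

## Alternatives that were turned down

**Alternative 1:** The disconnection is at C2–C3 and at the C3–O bond, leaving ring C open. In the forward key step the ring A diazoketone A1 is decomposed by a dirhodium carboxylate catalyst, the carbene is captured by the alcohol that supplies the C3 methoxy group, and the oxonium ylide is trapped by the ring B aldehyde A2 under a chiral phosphoric acid before proton shift, giving the aldol-type adduct A3.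
- For: it is convergent, it has the C4 carbonyl in place from the start so no benzylic oxidation is needed, and the oxygen pattern of ring B is fixed by A2 instead of by a Friedel–Crafts preference. On these three points it is stronger than the chosen route.
- Against: ylide trapping of this kind is best with donor–acceptor carbenes and reactive electrophiles. A1 gives an acceptor-only carbene whose ylide collapses quickly by proton shift to the simple O–H insertion product, and A2 is an electron-rich, ortho-substituted and therefore weak electrophile.
- Against: ring C must then be closed by displacing the benzylic hydroxyl of A3 with the ring A phenol. With this ring B that will go by ionisation, so the carbinol configuration set by the chiral acid is discarded and only C3 carries the stereochemical information. C3 is alpha to an aryl ketone from the moment it forms and must survive acidic removal of the methoxymethyl group and the cyclisation.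
- Step economy: A1 needs about four steps from 1 and A2 about two, so the total is no shorter.
- The chosen strategy instead sets C3 in a position that cannot enolise, using a reaction type with direct precedent.

**Alternative 2:** The disconnection is at C8a–O1 and C4a–C4, with ring A as an aryne. In the forward key step a fluoride source liberates the aryne from the silyl triflate A4, the secondary alkoxide of the hydroxy ester A5 adds at the aryne carbon remote from the methoxy group, and the aryl anion at C4a attacks the ester to give A6, which is the same compound as 11.
- For: this has the shortest endgame, since A6 is one hydrogenolysis from 12. Both stereocenters come ready-made from an anti-glycolate aldol, and the aryne regiochemistry agrees with the known preference of 3-alkoxyarynes. In endgame economy and in the pedigree of the stereocontrol it is stronger than the chosen route.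
- Against: the alkoxide of a beta-hydroxy ester under basic fluoride conditions is set up for retro-aldol cleavage of the very C2–C3 bond it carries, and its alpha-hydrogen is epimerisable.
- Against: secondary alkoxides add sluggishly to arynes, and the aryl anion can be quenched by proton transfer from a second hydroxyl before it reaches the ester, giving a plain aryl ether.
- Step economy: A4 and A5 each need about four steps, so the key step would risk two finished, expensive fragments and both stereocenters at once.
- In the chosen route a failed key step costs three steps and no stereocenter, and no beta-alkoxy carbonyl compound ever meets base.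

**Alternative 3:** The disconnection is at C3–C4, with C4 as an acyl-anion equivalent. In the forward key step a chiral triazolylidene carbene adds to the ring A aldehyde of the dialdehyde A7 and the resulting acyl-anion equivalent attacks the tethered aliphatic aldehyde; the C2 centre of A7 racemises quickly, so a dynamic kinetic resolution would give A8.
- For: ring C, the C4 ketone and both stereocenters arise in one catalytic step from a racemic precursor, and intramolecular carbene-catalysed benzoin closures to chromanones are precedented. In building the C4 oxidation level directly it is stronger than the chosen route.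
- Against: the carbene must choose the hindered, electron-rich, di-ortho-substituted ring A aldehyde over the unhindered aliphatic one. The opposite choice gives the regioisomeric acyloin with the ketone at C3.
- Against: A7 is an alpha-aryl, alpha-aryloxy acetaldehyde that is hard to make and to keep, and A8 is an alpha-hydroxy ketone open to ene-diol tautomerisation.
- Against: the C3 hydroxyl of A8 still has to be methylated on a base-labile dihydroflavonol, where ring opening, C2 epimerisation and dehydrogenation to the flavonol compete. That adds a step exactly where the skeleton is weakest.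
- The chosen strategy brings the methyl ether in with 4, never has a free 3-hydroxyl, and offers its catalyst a substrate with a single carbonyl group.

Key step: step 3

Assumption on 4: methoxyacetaldehyde is used as the anhydrous monomer, freshly distilled from the commercial material just before use.

Assumption on the catalyst: the sense of induction in step 3 is assigned from the usual shielding model of diarylprolinol silyl ether enamines (electrophile anti to the diaryl(silyloxy)methyl group of the s-trans E enamine); if the sense proved opposite, the enantiomeric catalyst would be used and nothing else changes.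

## Route

Step 1
Reactants: 1 3,4,5-trimethoxyphenol
Product: 2 6-hydroxy-2,3,4-trimethoxybenzaldehyde
Conditions: MgCl2, Et3N, (CH2O)n, MeCN, reflux
Reagents that add atoms: paraformaldehyde (as formaldehyde), C=O
Why: Magnesium-mediated ortho-formylation of a phenol (Casnati–Skattebøl): the magnesium phenoxide delivers formaldehyde to the ortho carbon and a second formaldehyde oxidises the bound benzylic alkoxide by hydride transfer; the two ortho positions of 1 are equivalent and the para position is blocked, so only one product is possible.

Step 2
Reactants: 2 6-hydroxy-2,3,4-trimethoxybenzaldehyde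
Product: 3 2-(hydroxymethyl)-3,4,5-trimethoxyphenol
Conditions: NaBH4 (1 equiv), THF/MeOH, 0 °C; pH 7 buffer, used at once
Reagents that add atoms: none
Why: Borohydride reduction of a salicylaldehyde to the saligenin-type alcohol; low temperature, one equivalent of hydride and a neutral work-up are chosen because the electron-rich benzylic alcohol ionises easily.

Step 3
Reactants: 3 2-(hydroxymethyl)-3,4,5-trimethoxyphenol, 4 methoxyacetaldehyde
Product: 6 (2S,3S)-3,5,6,7-tetramethoxy-3,4-dihydro-2H-chromen-2-ol, via ortho-quinone methide 5 (not isolated)
Conditions: 4 (3 equiv), (R)-α,α-diphenylprolinol trimethylsilyl ether (20 mol %), PhCO2H (20 mol %), CHCl3, rt, 3 added slowly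
Reagents that add atoms: none
Why: Benzoic acid protonates the benzylic hydroxyl of 3, and loss of water, pushed by the ortho hydroxyl and by the methoxy groups ortho and para to the benzylic carbon, releases ortho-quinone methide 5 at a low stationary concentration. The amine condenses with 4 to the E enamine, whose methoxy-bearing carbon is the nucleophilic terminus; it adds to the methide CH2 in a conjugate addition that rearomatises ring A and forms C3–C4. The ring A oxygen then adds to the iminium carbon in a 6-exo-trig closure that forms O1–C2 and ring C as a cyclic N,O-acetal, and the water released in the first stage hydrolyses it to lactol 6 and frees the catalyst. The closest known reaction type is the diarylprolinol silyl ether-catalysed formal [4+2] annulation of aldehydes with ortho-quinone methides generated in situ, which gives chroman-2-ols, together with the use of alpha-alkoxyacetaldehyde enamines in conjugate additions under the same catalysts. C3 is the one lasting stereocenter and is set by the catalyst: the diphenyl(silyloxy)methyl group blocks one face of the s-trans E enamine, and with the (R)-catalyst the open face leads to (3S); C2 is a hemiacetal carbon, forms as an anomeric mixture (trans anomer drawn) and is reset in step 4. The step needs regiocontrol, facial control and chemoselectivity: the first is fixed by polarity (nucleophilic enamine carbon to electrophilic CH2, oxygen to iminium carbon), the second by the catalyst, and the third by keeping 5 scarce beside an excess of 4, so that the enamine and not the free ring carbon of 3 or C8 of 6 captures the methide. The product aldehyde is alpha-branched and held as the lactol, so it should not re-enter the enamine cycle and C3 should not erode.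

Step 4
Reactants: 6 (2S,3S)-3,5,6,7-tetramethoxy-3,4-dihydro-2H-chromen-2-ol, 7 4-(benzyloxy)-3-methoxyphenol
Product: 8 4-(benzyloxy)-5-methoxy-2-[(2R,3S)-3,5,6,7-tetramethoxy-3,4-dihydro-2H-chromen-2-yl]phenol
Conditions: 7 (2 equiv), BF3·OEt2 (0.5 equiv), 4 Å MS, CH2Cl2, −40 → 0 °C
Reagents that add atoms: none
Why: Friedel–Crafts arylation of a lactol-derived oxocarbenium ion by a phenol, as in aryl C-glycoside synthesis (direct C-attack or O-aryl acetal followed by O-to-C shift, both leading ortho to the hydroxyl); the carbon of 7 ortho to OH and para to OMe is the most nucleophilic and the para position is blocked by OBn. Ring B adds anti to the C3 methoxy group, and reversible ionisation of the O1–C2 bond under the Lewis acid funnels material to the diequatorial 2,3-trans isomer, so C2 (R) is set by C3.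

Step 5
Reactants: 8 4-(benzyloxy)-5-methoxy-2-[(2R,3S)-3,5,6,7-tetramethoxy-3,4-dihydro-2H-chromen-2-yl]phenol
Product: 9 (2R,3S)-2-[2,5-bis(benzyloxy)-4-methoxyphenyl]-3,5,6,7-tetramethoxy-3,4-dihydro-2H-chromene
Conditions: BnBr, K2CO3, DMF, rt
Reagents that add atoms: benzyl bromide, BrCc1ccccc1
Why: Williamson etherification of the only free phenol; it is capped because a para-alkoxyphenol would be oxidised to a quinone in step 6, and room temperature keeps base-induced opening of ring C through the ring B phenoxide slow.

Step 6
Reactants: 9 (2R,3S)-2-[2,5-bis(benzyloxy)-4-methoxyphenyl]-3,5,6,7-tetramethoxy-3,4-dihydro-2H-chromene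
Product: 10 (2R,3S)-2-[2,5-bis(benzyloxy)-4-methoxyphenyl]-3,5,6,7-tetramethoxy-3,4-dihydro-2H-chromen-4-ol (both C4 epimers)
Conditions: DDQ (1.5 equiv), CH2Cl2/H2O (20:1), 0 °C → rt
Reagents that add atoms: water, O
Why: Benzylic oxidation by hydride abstraction with DDQ, the reaction used to functionalise C4 of protected flavan-3-ols; the C4 cation is stabilised by O1 and the C5 methoxy group ortho and the C7 methoxy group para to C4a and is trapped by water. The configuration at C4 does not matter because the centre is removed in step 7, and C2 and C3 are not touched.

Step 7
Reactants: 10 (2R,3S)-2-[2,5-bis(benzyloxy)-4-methoxyphenyl]-3,5,6,7-tetramethoxy-3,4-dihydro-2H-chromen-4-ol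
Product: 11 (2R,3R)-2-[2,5-bis(benzyloxy)-4-methoxyphenyl]-3,5,6,7-tetramethoxy-2,3-dihydro-4H-chromen-4-one
Conditions: Dess–Martin periodinane, CH2Cl2, 0 °C → rt
Reagents that add atoms: none
Why: Dess–Martin oxidation of a secondary benzylic alcohol under non-basic conditions, so the newly enolisable C3 and the base-labile O1–C2 bond are not disturbed; the C3 descriptor changes from S to R only because C4 now outranks C2.

Step 8
Reactants: 11 (2R,3R)-2-[2,5-bis(benzyloxy)-4-methoxyphenyl]-3,5,6,7-tetramethoxy-2,3-dihydro-4H-chromen-4-one
Product: 12 (2R,3R)-2-(2,5-dihydroxy-4-methoxyphenyl)-3,5,6,7-tetramethoxy-2,3-dihydro-4H-chromen-4-one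
Conditions: H2 (1 atm), 10% Pd/C, EtOAc, rt, short reaction time, degassed work-up
Reagents that add atoms: none
Why: Hydrogenolysis of aryl benzyl ethers under neutral conditions, standard for benzyl-protected flavanones; the vinylogous-ester-like C4 ketone is reduced slowly under these conditions, and neither stereocenter is exposed to acid or base.

## Compound list

1 | 3,4,5-trimethoxyphenol | COc1cc(O)cc(OC)c1OC | starting material
2 | 6-hydroxy-2,3,4-trimethoxybenzaldehyde | COc1cc(O)c(C=O)c(OC)c1OC | intermediate
3 | 2-(hydroxymethyl)-3,4,5-trimethoxyphenol | COc1cc(O)c(CO)c(OC)c1OC | intermediate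
4 | methoxyacetaldehyde | COCC=O | starting material
5 | 3,4,5-trimethoxy-6-methylidenecyclohexa-2,4-dien-1-one (ortho-quinone methide of ring A) | O=C1C=C(OC)C(OC)=C(OC)C1=C | intermediate (not isolated)
6 | (2S,3S)-3,5,6,7-tetramethoxy-3,4-dihydro-2H-chromen-2-ol (trans anomer drawn; anomers interconvert) | O[C@H]1Oc2cc(OC)c(OC)c(OC)c2C[C@@H]1OC | intermediate
7 | 4-(benzyloxy)-3-methoxyphenol | COc1cc(O)ccc1OCc1ccccc1 | starting material
8 | 4-(benzyloxy)-5-methoxy-2-[(2R,3S)-3,5,6,7-tetramethoxy-3,4-dihydro-2H-chromen-2-yl]phenol | COc1cc(O)c([C@H]2Oc3cc(OC)c(OC)c(OC)c3C[C@@H]2OC)cc1OCc1ccccc1 | intermediate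
9 | (2R,3S)-2-[2,5-bis(benzyloxy)-4-methoxyphenyl]-3,5,6,7-tetramethoxy-3,4-dihydro-2H-chromene | COc1cc(OCc2ccccc2)c([C@H]3Oc4cc(OC)c(OC)c(OC)c4C[C@@H]3OC)cc1OCc1ccccc1 | intermediate
10 | (2R,3S)-2-[2,5-bis(benzyloxy)-4-methoxyphenyl]-3,5,6,7-tetramethoxy-3,4-dihydro-2H-chromen-4-ol (C4 epimers) | COc1cc(OCc2ccccc2)c([C@H]3Oc4cc(OC)c(OC)c(OC)c4C(O)[C@@H]3OC)cc1OCc1ccccc1 | intermediate
11 | (2R,3R)-2-[2,5-bis(benzyloxy)-4-methoxyphenyl]-3,5,6,7-tetramethoxy-2,3-dihydro-4H-chromen-4-one | COc1cc(OCc2ccccc2)c([C@H]3Oc4cc(OC)c(OC)c(OC)c4C(=O)[C@@H]3OC)cc1OCc1ccccc1 | intermediate
12 | (2R,3R)-2-(2,5-dihydroxy-4-methoxyphenyl)-3,5,6,7-tetramethoxy-2,3-dihydro-4H-chromen-4-one | COc1cc(O)c([C@H]2Oc3cc(OC)c(OC)c(OC)c3C(=O)[C@@H]2OC)cc1O | target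

## Step count and least certain steps

Total step count: 8. Longest linear sequence: 8 steps (1 to 12); 4 and 7 are bought and enter in steps 3 and 4.

**Step 3 (key step).**
- What may go wrong: the unsubstituted methide has no steric protection, so it may be consumed by C-alkylation of a second molecule of 3 or of the product at C8 (oligomerisation) before the enamine reaches it.
- It may also N-alkylate the amine catalyst and stall turnover.
- Facial discrimination may fall if the alkoxy enamine populates its Z isomer or if ionisation of 3 needs warming.
- Self-aldol of 4 would drain the aldehyde.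
- Fallback, from 1 back to 6, with C3 taken from the chiral pool. Phenol 1 would be protected (MOMCl, i-Pr2NEt) as 1,2,3-trimethoxy-5-(methoxymethoxy)benzene F1. Lithiation between the acetal oxygen and the neighbouring methoxy group (n-BuLi, THF, 0 °C), then opening of (S)-benzyl glycidyl ether at its terminal carbon (BF3·OEt2, −78 °C), should give (2S)-1-(benzyloxy)-3-[2,3,4-trimethoxy-6-(methoxymethoxy)phenyl]propan-2-ol F2. O-methylation (NaH, MeI) would give 1-[(2S)-3-(benzyloxy)-2-methoxypropyl]-2,3,4-trimethoxy-6-(methoxymethoxy)benzene F3. Hydrogenolysis (H2, Pd/C) would give (2S)-2-methoxy-3-[2,3,4-trimethoxy-6-(methoxymethoxy)phenyl]propan-1-ol F4, and Dess–Martin oxidation (2S)-2-methoxy-3-[2,3,4-trimethoxy-6-(methoxymethoxy)phenyl]propanal F5. Aqueous acid (2 M HCl, THF, rt) would remove the acetal, and the freed phenol closes onto the aldehyde to give 6.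

**Step 4.**
- What may go wrong: the Lewis acid can re-ionise the O1–C2 bond of the product, and a second molecule of 7 may then add to the ring B-stabilised cation (double arylation with ring opening).
- C8 of a second molecule of 6 may compete with 7 as the nucleophile.
- Loss of H3 from the oxocarbenium ion and reprotonation would scramble C3.
- Fallback, from 7 and 6 back to 9 by carbonyl addition and ring closure in place of the Friedel–Crafts reaction. Phenol 7 would be brominated para to its methoxy group (NBS, MeCN, 0 °C) to 4-(benzyloxy)-2-bromo-5-methoxyphenol F6 and benzylated (BnBr, K2CO3) to 1,4-bis(benzyloxy)-2-bromo-5-methoxybenzene F7. Bromine–lithium exchange (n-BuLi, THF, −78 °C) and addition of the aryllithium to the lithium salt of 6, which reacts through its open hydroxy-aldehyde form, should give (2S)-1-[2,5-bis(benzyloxy)-4-methoxyphenyl]-3-(6-hydroxy-2,3,4-trimethoxyphenyl)-2-methoxypropan-1-ol F8 as a mixture of carbinol epimers. Acid-catalysed cyclodehydration (TsOH cat., CH2Cl2, rt) through the ring B benzylic cation would close ring C to the trans flavan 9 under thermodynamic control, so step 5 is no longer needed.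

**Step 6.**
- What may go wrong: hydride abstraction at C2, which is benzylic to the electron-rich ring B and adjacent to O1, may compete with abstraction at C4.
- A benzyl ether methylene may be oxidised, or the reaction may over-oxidise.
- Fallback, from 8 back to 12, with ring B made electron-poor before the oxidation and no hydrogenation after the ketone is in place. Hydrogenolysis of 8 (H2, Pd/C) would give 2-methoxy-5-[(2R,3S)-3,5,6,7-tetramethoxy-3,4-dihydro-2H-chromen-2-yl]benzene-1,4-diol F9. Acetylation (Ac2O, pyridine) would give 2-methoxy-5-[(2R,3S)-3,5,6,7-tetramethoxy-3,4-dihydro-2H-chromen-2-yl]-1,4-phenylene diacetate F10. DDQ in wet CH2Cl2 should then give 2-[(2R,3S)-4-hydroxy-3,5,6,7-tetramethoxy-3,4-dihydro-2H-chromen-2-yl]-5-methoxy-1,4-phenylene diacetate F11, and Dess–Martin oxidation 2-methoxy-5-[(2R,3R)-3,5,6,7-tetramethoxy-4-oxo-3,4-dihydro-2H-chromen-2-yl]-1,4-phenylene diacetate F12. Acid methanolysis (HCl in MeOH, 0 °C → rt) would release 12.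

**Step 2.**
- What may go wrong: the product may ionise to the methide during reduction or work-up, leading to over-reduction to the methylphenol or to self-condensation on concentration.
- Fallback, from 1 back to 6, replacing the labile alcohol by a storable methide precursor. A Mannich reaction of 1 (aqueous Me2NH, aqueous CH2O, EtOH) would give 2-[(dimethylamino)methyl]-3,4,5-trimethoxyphenol F13. Quaternisation (MeI, acetone) would give (6-hydroxy-2,3,4-trimethoxyphenyl)-N,N,N-trimethylmethanaminium iodide F14. This salt releases methide 5 with mild base (NaHCO3, CH2Cl2/H2O, rt) in the presence of 4 and the same amine catalyst, giving 6.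

## Further compounds

F1 | step 3 | 1,2,3-trimethoxy-5-(methoxymethoxy)benzene | COCOc1cc(OC)c(OC)c(OC)c1
F2 | step 3 | (2S)-1-(benzyloxy)-3-[2,3,4-trimethoxy-6-(methoxymethoxy)phenyl]propan-2-ol | O[C@@H](Cc1c(OCOC)cc(OC)c(OC)c1OC)COCc1ccccc1
F3 | step 3 | 1-[(2S)-3-(benzyloxy)-2-methoxypropyl]-2,3,4-trimethoxy-6-(methoxymethoxy)benzene | CO[C@@H](Cc1c(OCOC)cc(OC)c(OC)c1OC)COCc1ccccc1
F4 | step 3 | (2S)-2-methoxy-3-[2,3,4-trimethoxy-6-(methoxymethoxy)phenyl]propan-1-ol | CO[C@@H](Cc1c(OCOC)cc(OC)c(OC)c1OC)CO
F5 | step 3 | (2S)-2-methoxy-3-[2,3,4-trimethoxy-6-(methoxymethoxy)phenyl]propanal | CO[C@@H](Cc1c(OCOC)cc(OC)c(OC)c1OC)C=O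
F6 | step 4 | 4-(benzyloxy)-2-bromo-5-methoxyphenol | COc1cc(O)c(Br)cc1OCc1ccccc1
F7 | step 4 | 1,4-bis(benzyloxy)-2-bromo-5-methoxybenzene | COc1cc(OCc2ccccc2)c(Br)cc1OCc1ccccc1
F8 | step 4 | (2S)-1-[2,5-bis(benzyloxy)-4-methoxyphenyl]-3-(6-hydroxy-2,3,4-trimethoxyphenyl)-2-methoxypropan-1-ol (C1 epimers) | COc1cc(OCc2ccccc2)c(C(O)[C@@H](OC)Cc2c(O)cc(OC)c(OC)c2OC)cc1OCc1ccccc1
F9 | step 6 | 2-methoxy-5-[(2R,3S)-3,5,6,7-tetramethoxy-3,4-dihydro-2H-chromen-2-yl]benzene-1,4-diol | COc1cc(O)c([C@H]2Oc3cc(OC)c(OC)c(OC)c3C[C@@H]2OC)cc1O
F10 | step 6 | 2-methoxy-5-[(2R,3S)-3,5,6,7-tetramethoxy-3,4-dihydro-2H-chromen-2-yl]-1,4-phenylene diacetate | COc1cc(OC(C)=O)c([C@H]2Oc3cc(OC)c(OC)c(OC)c3C[C@@H]2OC)cc1OC(C)=O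
F11 | step 6 | 2-[(2R,3S)-4-hydroxy-3,5,6,7-tetramethoxy-3,4-dihydro-2H-chromen-2-yl]-5-methoxy-1,4-phenylene diacetate (C4 epimers) | COc1cc(OC(C)=O)c([C@H]2Oc3cc(OC)c(OC)c(OC)c3C(O)[C@@H]2OC)cc1OC(C)=O
F12 | step 6 | 2-methoxy-5-[(2R,3R)-3,5,6,7-tetramethoxy-4-oxo-3,4-dihydro-2H-chromen-2-yl]-1,4-phenylene diacetate | COc1cc(OC(C)=O)c([C@H]2Oc3cc(OC)c(OC)c(OC)c3C(=O)[C@@H]2OC)cc1OC(C)=O
F13 | step 2 | 2-[(dimethylamino)methyl]-3,4,5-trimethoxyphenol | COc1cc(O)c(CN(C)C)c(OC)c1OC
F14 | step 2 | (6-hydroxy-2,3,4-trimethoxyphenyl)-N,N,N-trimethylmethanaminium iodide | COc1cc(O)c(C[N+](C)(C)C)c(OC)c1OC.[I-]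
A1 | alternative 1 | 2-diazo-1-[2,3,4-trimethoxy-6-(methoxymethoxy)phenyl]ethan-1-one | COCOc1cc(OC)c(OC)c(OC)c1C(=O)C=[N+]=[N-]
A2 | alternative 1 | 2,5-bis(benzyloxy)-4-methoxybenzaldehyde | COc1cc(OCc2ccccc2)c(C=O)cc1OCc1ccccc1
A3 | alternative 1 | (2R,3R)-3-[2,5-bis(benzyloxy)-4-methoxyphenyl]-3-hydroxy-2-methoxy-1-[2-(methoxymethoxy)-4,5,6-trimethoxyphenyl]propan-1-one | COCOc1cc(OC)c(OC)c(OC)c1C(=O)[C@H](OC)[C@H](O)c1cc(OCc2ccccc2)c(OC)cc1OCc1ccccc1
A4 | alternative 2 | 3,4,5-trimethoxy-2-(trimethylsilyl)phenyl trifluoromethanesulfonate | COc1cc(OS(=O)(=O)C(F)(F)F)c([Si](C)(C)C)c(OC)c1OC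
A5 | alternative 2 | methyl (2R,3R)-3-[2,5-bis(benzyloxy)-4-methoxyphenyl]-3-hydroxy-2-methoxypropanoate | COc1cc(OCc2ccccc2)c([C@@H](O)[C@@H](OC)C(=O)OC)cc1OCc1ccccc1
A6 | alternative 2 | (2R,3R)-2-[2,5-bis(benzyloxy)-4-methoxyphenyl]-3,5,6,7-tetramethoxychroman-4-one | COc1cc(OCc2ccccc2)c([C@H]3Oc4cc(OC)c(OC)c(OC)c4C(=O)[C@@H]3OC)cc1OCc1ccccc1
A7 | alternative 3 | rac-6-{1-[2,5-bis(benzyloxy)-4-methoxyphenyl]-2-oxoethoxy}-2,3,4-trimethoxybenzaldehyde | COc1cc(OCc2ccccc2)c(C(C=O)Oc2cc(OC)c(OC)c(OC)c2C=O)cc1OCc1ccccc1
A8 | alternative 3 | (2R,3R)-2-[2,5-bis(benzyloxy)-4-methoxyphenyl]-3-hydroxy-5,6,7-trimethoxychroman-4-one | COc1cc(OCc2ccccc2)c([C@H]3Oc4cc(OC)c(OC)c(OC)c4C(=O)[C@@H]3O)cc1OCc1ccccc1
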